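**Strategy.** Ring B is a 2-bromo-1-methylcyclohexanol whose OH (C-1, axial) and Br (C-2, equatorial) are cis, an arrangement that alkene bromohydration cannot deliver. The C-1/C-2 bond is therefore the one made in closing that ring. An acyclic 7,7-dibromo-2-ketone, cut from (R)-limonene oxide, is closed by SmI2: the carbenoid carbon becomes CHBr and the ketone carbon the tertiary carbinol, so ring, bond and both stereocentres arise in one stereoconvergent operation under control of the C-4 stereocentre. The isopropenyl group of the resulting bromohydrin is then brominated at its methyl group and joined to the kinetic enolate of (S)-carvone. Reductive enone transposition and a reagent-controlled epoxidation complete ring A.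

Key step: step 3

Assumption: commercial (+)-limonene oxide is the (4R)-1,2-epoxide as a cis/trans mixture; both epimers give the same keto-aldehyde in step 1.

Step 1
Reactants: 1 (+)-limonene 1,2-oxide, (4R)-1-methyl-4-(prop-1-en-2-yl)-7-oxabicyclo[4.1.0]heptane (cis/trans mixture)
Product: 3 (3R)-6-oxo-3-(prop-1-en-2-yl)heptanal, via trans-diol 2 (not isolated)
Conditions: H5IO6, THF/H2O, 0 °C to rt
Reagents that add atoms: water, O
Why: Acid-mediated epoxide hydrolysis followed by periodate glycol cleavage (Malaprade reaction) opens the ring between C-1 and C-2 without touching the C-4 stereocentre or the isopropenyl group, and both epoxide epimers converge on one keto-aldehyde.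

Step 2
Reactants: 3 (3R)-6-oxo-3-(prop-1-en-2-yl)heptanal
Product: 4 (5R)-7,7-dibromo-5-(prop-1-en-2-yl)heptan-2-one
Conditions: (PhO)3P, Br2, Et3N, CH2Cl2, −78 °C (reagent preformed, then 3)
Reagents that add atoms: bromine (delivered as the triphenyl phosphite adduct), BrBr
Why: Deoxygenative gem-dibromination of the aldehyde by the preformed triphenyl phosphite–bromine adduct (Appel-type oxyphosphonium displacement) should be selective at −78 °C, where an aldehyde reacts much faster than a methyl ketone and no free bromine remains for the alkene.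

Step 3
Reactants: 4 (5R)-7,7-dibromo-5-(prop-1-en-2-yl)heptan-2-one
Product: 6 (1S,2R,4R)-2-bromo-1-methyl-4-(prop-1-en-2-yl)cyclohexan-1-ol, via bromoalkylsamarium carbenoid 5 (not isolated)
Conditions: SmI2 (2.2 equiv, slow addition), THF, −78 °C to −20 °C; then aq. NH4Cl
Reagents that add atoms: none
Why: Proposed new method: two single-electron transfers from SmI2 turn one C–Br bond of the CHBr2 group into a C–Sm bond, and the alpha-bromoalkyl samarium carbenoid 5 adds to the tethered methyl ketone in Barbier fashion, so that C-2 (CHBr) and C-1 (C(OH)CH3) of ring B are joined and the trivalent samarium alkoxide is protonated on work-up. The closest known reactions are the SmI2-promoted halomethylation of ketones with dihalomethanes to halohydrins and the SmI2 Barbier cyclisation of halo ketones; closing a ring with a substituted gem-dibromide is the new element. The six-membered ring closes in the 6-exo-trig mode at the carbonyl carbon. The two diastereotopic bromines need not be differentiated, because the intermediate radical is planar and the carbenoid epimerises, so both new stereocentres are set in the chair transition state of C–C bond formation: the existing stereocentre (C-5 of 4, C-4 of the ring) places its isopropenyl group equatorial, the ketone methyl and the bromine take the other equatorial sites, and the carbonyl oxygen sits axial where samarium bridges it to the carbenoid carbon, which gives OH cis to Br and cis to the C-4 substituent, that is (1S,2R). The step needs reduction of the gem-dibromide in preference to the ketone (secured by the much easier reduction of CHBr2 than of a dialkyl ketone by SmI2 in THF without HMPA) and no further reduction of the beta-bromo alkoxide (secured by 2.2 equivalents, slow addition and low temperature). A cis-bromohydrin cannot close to an epoxide, so any trans isomer could afterwards be removed as the epoxide by brief base treatment.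

Step 4
Reactants: 6 (1S,2R,4R)-2-bromo-1-methyl-4-(prop-1-en-2-yl)cyclohexan-1-ol
Product: 7 {[(1S,2R,4R)-2-bromo-1-methyl-4-(prop-1-en-2-yl)cyclohexyl]oxy}trimethylsilane
Conditions: Me3SiOTf, 2,6-lutidine, CH2Cl2, −78 °C
Reagents that add atoms: trimethylsilyl triflate, C[Si](C)(C)OS(=O)(=O)C(F)(F)F
Why: Silylation of the tertiary alcohol removes the only acidic proton before the enolate alkylation and keeps the hydroxyl from trapping the bromonium ion of step 5 as a cineole-type bicyclic ether.

Step 5
Reactants: 7 {[(1S,2R,4R)-2-bromo-1-methyl-4-(prop-1-en-2-yl)cyclohexyl]oxy}trimethylsilane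
Product: 8 {[(1S,2R,4R)-2-bromo-4-(3-bromoprop-1-en-2-yl)-1-methylcyclohexyl]oxy}trimethylsilane
Conditions: NBS, Yb(OTf)3 (cat.), Me3SiCl (cat.), CH2Cl2/THF, 0 °C to rt
Reagents that add atoms: N-bromosuccinimide, BrN1C(=O)CCC1=O
Why: Lewis-acid-promoted ene-type allylic bromination of the 1,1-disubstituted alkene (bromonium formation, loss of a methyl proton) should turn the isopropenyl group into a 2-(bromomethyl)vinyl group, the only alkene in the molecule.

Step 6
Reactants: 9 (S)-(+)-carvone; 8 {[(1S,2R,4R)-2-bromo-4-(3-bromoprop-1-en-2-yl)-1-methylcyclohexyl]oxy}trimethylsilane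
Product: 11 (5S,6R)-6-{2-[(1R,3R,4S)-3-bromo-4-methyl-4-(trimethylsilyloxy)cyclohexyl]prop-2-en-1-yl}-2-methyl-5-(prop-1-en-2-yl)cyclohex-2-en-1-one, via lithium dienolate 10 (not isolated)
Conditions: LiN(i-Pr)2, THF, −78 °C; then 8, −78 °C to −30 °C
Reagents that add atoms: none
Why: Kinetic deprotonation of carvone at C-6 and SN2 alkylation of the cross-conjugated enolate by the allylic bromide should place the side chain anti to the adjacent C-5 isopropenyl group (6R, trans), which is also the thermodynamic configuration.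

Step 7
Reactants: 11 (5S,6R)-6-{2-[(1R,3R,4S)-3-bromo-4-methyl-4-(trimethylsilyloxy)cyclohexyl]prop-2-en-1-yl}-2-methyl-5-(prop-1-en-2-yl)cyclohex-2-en-1-one
Product: 12 N'-[(5S,6R)-6-{2-[(1R,3R,4S)-3-bromo-4-hydroxy-4-methylcyclohexyl]prop-2-en-1-yl}-2-methyl-5-(prop-1-en-2-yl)cyclohex-2-en-1-ylidene]-4-methylbenzenesulfonohydrazide
Conditions: TsNHNH2, PPTS (cat.), EtOH, rt to 40 °C
Reagents that add atoms: p-toluenesulfonyl hydrazide, Cc1ccc(cc1)S(=O)(=O)NN
Why: Acid-catalysed condensation of the enone with the sulfonyl hydrazide gives the tosylhydrazone, and the same acidic ethanol solvolyses the tertiary trimethylsilyl ether, which is no longer needed.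

Step 8
Reactants: 12 tosylhydrazone of the desilylated enone
Product: 14 (1S,2R,4R)-2-bromo-1-methyl-4-{3-[(1S,6S)-3-methyl-6-(prop-1-en-2-yl)cyclohex-2-en-1-yl]prop-1-en-2-yl}cyclohexan-1-ol, via allylic diazene 13 (not isolated)
Conditions: catecholborane, CHCl3, 0 °C; then NaOAc·3H2O, reflux
Reagents that add atoms: none
Why: Reduction of the alpha,beta-unsaturated tosylhydrazone with 1,3-transposition: hydride adds to C=N, sulfinate is eliminated, and the allylic diazene loses N2 in a retro-ene reaction that moves the double bond to the former carbonyl carbon and leaves both ring A stereocentres untouched.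

Step 9
Reactants: 14 (1S,2R,4R)-2-bromo-1-methyl-4-{3-[(1S,6S)-3-methyl-6-(prop-1-en-2-yl)cyclohex-2-en-1-yl]prop-1-en-2-yl}cyclohexan-1-ol
Product: 15 (1S,2R,4R)-2-bromo-1-methyl-4-{3-[(1R,2R,3S,6S)-6-methyl-3-(prop-1-en-2-yl)-7-oxabicyclo[4.1.0]heptan-2-yl]prop-1-en-2-yl}cyclohexan-1-ol (CNP0213097.1)
Conditions: 1,2:4,5-di-O-isopropylidene-β-D-erythro-2,3-hexodiulo-2,6-pyranose (D-fructose-derived ketone, 0.3 equiv), Oxone (2KHSO5·KHSO4·K2SO4), K2CO3, Bu4NHSO4, MeCN/dimethoxymethane, aq. Na2B4O7 buffer (pH 10.5), 0 °C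
Reagents that add atoms: Oxone (potassium peroxymonosulfate), [K+].[O-]S(=O)(=O)OO
Why: Shi asymmetric epoxidation: the chiral dioxirane should attack the trisubstituted ring A alkene much faster than the two 1,1-disubstituted alkenes, and by the spiro transition-state model (same sense as for 1-phenylcyclohexene) the D-fructose-derived ketone delivers oxygen to the face syn to the C-2 side chain, setting the (1R,6S) epoxide under catalyst control against the expected substrate bias, while the cis-bromohydrin cannot cyclise at pH 10.5.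

**Compound list**

1 | (+)-limonene 1,2-oxide, (4R)-1-methyl-4-(prop-1-en-2-yl)-7-oxabicyclo[4.1.0]heptane, cis/trans mixture | C=C(C)[C@@H]1CCC2(C)OC2C1 | starting material
2 | (1S,2S,4R)-1-methyl-4-(prop-1-en-2-yl)cyclohexane-1,2-diol (trans-diaxial diol) | C=C(C)[C@@H]1CC[C@](C)(O)[C@@H](O)C1 | intermediate
3 | (3R)-6-oxo-3-(prop-1-en-2-yl)heptanal | C=C(C)[C@@H](CC=O)CCC(C)=O | intermediate
4 | (5R)-7,7-dibromo-5-(prop-1-en-2-yl)heptan-2-one | C=C(C)[C@@H](CC(Br)Br)CCC(C)=O | intermediate
5 | [(3R)-1-bromo-6-oxo-3-(prop-1-en-2-yl)heptyl]samarium diiodide (carbenoid, C-1 configuration labile) | C=C(C)[C@@H](CC(Br)[Sm](I)I)CCC(C)=O | intermediate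
6 | (1S,2R,4R)-2-bromo-1-methyl-4-(prop-1-en-2-yl)cyclohexan-1-ol (OH and Br cis, Br equatorial) | C=C(C)[C@@H]1CC[C@](C)(O)[C@H](Br)C1 | intermediate
7 | {[(1S,2R,4R)-2-bromo-1-methyl-4-(prop-1-en-2-yl)cyclohexyl]oxy}trimethylsilane | C=C(C)[C@@H]1CC[C@](C)(O[Si](C)(C)C)[C@H](Br)C1 | intermediate
8 | {[(1S,2R,4R)-2-bromo-4-(3-bromoprop-1-en-2-yl)-1-methylcyclohexyl]oxy}trimethylsilane | C=C(CBr)[C@@H]1CC[C@](C)(O[Si](C)(C)C)[C@H](Br)C1 | intermediate
9 | (S)-(+)-carvone, (5S)-2-methyl-5-(prop-1-en-2-yl)cyclohex-2-en-1-one | CC1=CC[C@@H](CC1=O)C(C)=C | starting material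
10 | lithium (3S)-6-methyl-3-(prop-1-en-2-yl)cyclohexa-1,5-dien-1-olate (kinetic enolate of 9) | CC1=CC[C@@H](C=C1O[Li])C(C)=C | intermediate
11 | (5S,6R)-6-{2-[(1R,3R,4S)-3-bromo-4-methyl-4-(trimethylsilyloxy)cyclohexyl]prop-2-en-1-yl}-2-methyl-5-(prop-1-en-2-yl)cyclohex-2-en-1-one | C=C(C[C@@H]1[C@@H](C(=C)C)CC=C(C)C1=O)[C@@H]1CC[C@](C)(O[Si](C)(C)C)[C@H](Br)C1 | intermediate
12 | N'-[(5S,6R)-6-{2-[(1R,3R,4S)-3-bromo-4-hydroxy-4-methylcyclohexyl]prop-2-en-1-yl}-2-methyl-5-(prop-1-en-2-yl)cyclohex-2-en-1-ylidene]-4-methylbenzenesulfonohydrazide | C=C(C[C@@H]1[C@@H](C(=C)C)CC=C(C)C1=NNS(=O)(=O)c1ccc(C)cc1)[C@@H]1CC[C@](C)(O)[C@H](Br)C1 | intermediate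
13 | allylic diazene: 12 with C=N–NHTs replaced by CH–N=NH (hydroxyl shown free) | C=C(C[C@@H]1[C@@H](C(=C)C)CC=C(C)C1N=N)[C@@H]1CC[C@](C)(O)[C@H](Br)C1 | intermediate
14 | (1S,2R,4R)-2-bromo-1-methyl-4-{3-[(1S,6S)-3-methyl-6-(prop-1-en-2-yl)cyclohex-2-en-1-yl]prop-1-en-2-yl}cyclohexan-1-ol | C=C(C[C@@H]1[C@@H](C(=C)C)CCC(C)=C1)[C@@H]1CC[C@](C)(O)[C@H](Br)C1 | intermediate
15 | (1S,2R,4R)-2-bromo-1-methyl-4-{3-[(1R,2R,3S,6S)-6-methyl-3-(prop-1-en-2-yl)-7-oxabicyclo[4.1.0]heptan-2-yl]prop-1-en-2-yl}cyclohexan-1-ol | C=C(C[C@@H]1[C@@H](C(=C)C)CC[C@]2(C)O[C@H]12)[C@@H]1CC[C@](C)(O)[C@H](Br)C1 | target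

**Step count.** Total: 9 steps. Longest linear sequence: 9 steps (1 to 15); (S)-carvone 9 enters at step 6.

**Steps most likely to fail**

Step 3 (carries the proposed method). What may go wrong: over-reduction, in which the carbenoid or the beta-bromo alkoxide is reduced further and the ring closes to the cycloalkene; or closure through a chair with axial methyl or axial bromine, which erodes the cis selectivity.

Step 9. What may go wrong: poor facial selectivity, because the reagent has to override the substrate's preference for attack anti to the C-2 side chain, and partial epoxidation of the 1,1-disubstituted alkenes. Fallback, from 10 and 7 back to 15: the epoxide is set by a hydroxyl-directed epoxidation before the fragments are joined, and the union becomes an sp3–sp2 cross-coupling. Enolate 10 and monomeric formaldehyde should give trans-6-(hydroxymethyl)carvone F1. TsNHNH2 in EtOH should give its tosylhydrazone F2, and catecholborane followed by NaOAc·3H2O the homoallylic alcohol F3. VO(acac)2/t-BuOOH should epoxidise the ring alkene of F3 syn to the CH2OH group to give epoxy alcohol F4, and I2/PPh3/imidazole the epoxy iodide F5. On the other side, ozonolysis of 7 (O3, CH2Cl2, −78 °C; Me2S) should give methyl ketone F6, and KN(SiMe3)2/PhNTf2 its terminal enol triflate F7. Zinc insertion into F5 (Zn, LiCl, THF) should give alkylzinc iodide F8. Negishi coupling with F7 (Pd(PPh3)4, a zerovalent palladium catalyst, THF, 50 °C) should give the silyl ether of the target F9, and K2CO3/MeOH should free 15.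

Step 2. What may go wrong: loss of chemoselectivity, with the methyl ketone converted to a vinyl bromide, or bromine addition to the isopropenyl alkene. Fallback, from 3 back to 4: the aldehyde alone is condensed with 1,2-bis(tert-butyldimethylsilyl)hydrazine (Sc(OTf)3 cat.) to the N-silyl hydrazone F10. CuBr2/Et3N in MeOH should then oxidise F10 to the gem-dibromide 4 with loss of N2, without free bromine or strong acid.

**Further compounds**

F1 | step 9 | trans-6-(hydroxymethyl)carvone (CH2OH anti to the 5-isopropenyl group) | OC[C@@H]1[C@@H](C(=C)C)CC=C(C)C1=O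
F2 | step 9 | tosylhydrazone of F1 | OC[C@@H]1[C@@H](C(=C)C)CC=C(C)C1=NNS(=O)(=O)c1ccc(C)cc1
F3 | step 9 | [trans-3-methyl-6-(prop-1-en-2-yl)cyclohex-2-en-1-yl]methanol | OC[C@@H]1[C@@H](C(=C)C)CCC(C)=C1
F4 | step 9 | [6-methyl-3-(prop-1-en-2-yl)-7-oxabicyclo[4.1.0]heptan-2-yl]methanol (epoxide syn to CH2OH, anti to isopropenyl) | OC[C@@H]1[C@@H](C(=C)C)CC[C@]2(C)O[C@H]12
F5 | step 9 | 2-(iodomethyl)-6-methyl-3-(prop-1-en-2-yl)-7-oxabicyclo[4.1.0]heptane (same configuration as F4) | IC[C@@H]1[C@@H](C(=C)C)CC[C@]2(C)O[C@H]12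
F6 | step 9 | 1-[(1R,3R,4S)-3-bromo-4-methyl-4-(trimethylsilyloxy)cyclohexyl]ethan-1-one | CC(=O)[C@@H]1CC[C@](C)(O[Si](C)(C)C)[C@H](Br)C1
F7 | step 9 | 1-[(1R,3R,4S)-3-bromo-4-methyl-4-(trimethylsilyloxy)cyclohexyl]ethenyl triflate | C=C(OS(=O)(=O)C(F)(F)F)[C@@H]1CC[C@](C)(O[Si](C)(C)C)[C@H](Br)C1
F8 | step 9 | alkylzinc iodide from F5 | I[Zn]C[C@@H]1[C@@H](C(=C)C)CC[C@]2(C)O[C@H]12
F9 | step 9 | trimethylsilyl ether of 15 | C=C(C[C@@H]1[C@@H](C(=C)C)CC[C@]2(C)O[C@H]12)[C@@H]1CC[C@](C)(O[Si](C)(C)C)[C@H](Br)C1
F10 | step 2 | N-(tert-butyldimethylsilyl)hydrazone of the aldehyde of 3 | C=C(C)[C@@H](CC=NN[Si](C)(C)C(C)(C)C)CCC(C)=O
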